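Retrosynthesis: the C9–O ester between the halves is cut first; in the lactone half the C8(=O)–O lactone bond, the C6–C7 bond and the C5=C6 alkene are cut back to a cis-dialdehyde, this to the C5=C8 bond of a cyclobutene, and the cyclobutene at C4a–C5 and C8a–C8 to (S)-4-isopropylcyclohex-2-enone and acetylene. The other half is cut at its two C–CH2OH bonds, its side-chain C=C and the C6'–C bond to (R)-4-isopropylcyclohex-2-enone, because the target SMILES places the two halves in opposite enantiomeric series.
Enabling feature: on the cyclohexane of the lactone half the ring-fusion carbons C4a and C8a hold the alkenyl CH (C5) and the lactone C=O (C8) on one face, anti to the isopropyl group on C4; this is the imprint a cis-fused cyclobutene leaves after oxidative cleavage.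
Forward: enone, [2+2] closure of the four-membered ring (opened later by ozone), hydroxymethyl addition at C1, dialdehyde, C5 olefination and C8 oxidation, Stille hydroxymethylation, seven-membered lactone. The other half arises by conjugate vinylation/enol triflate, ozonolysis, Wittig and twofold Stille coupling; Yamaguchi union and deprotection finish.
Stereochemistry: C4 and C1' from enantioselective deprotonation of 4-isopropylcyclohexanone with either enantiomer of a chiral lithium amide; C4a and C8a from the photocycloaddition (anti to isopropyl, cis fusion); C1 from convex-face Grignard addition; C6' from anti conjugate addition; alkene geometry from stabilised-ylide Wittig reactions plus stereoretentive Stille couplings.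

Key step: step 3

Locants used below: lactone half C1 (carbinol carbon), C4 (isopropyl), C4a, C5 (alkenyl CH), C6, C7 (OCH2), C8 (lactone C=O), C8a, C9 (exocyclic CH2O on C1); other half C1' (isopropyl), C4' (ring carbon bearing CH2O), C5' (ring =CH), C6' (side-chain carbon). In the lactone half C4a–C5, C8a–C8 and C1–O lie on one face, the isopropyl group and C1–C9 on the other.
Assumption: lithium (S,S)-bis(1-phenylethyl)amide is taken to give the (R)-silyl enol ether 3 (hence the (S)-enone) and its mirror image the (S)-enol ether 24, the sense usual for 4-alkylcyclohexanones; if the sense is opposite, the two amines change places.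

Step 1
Reactants: 1 4-isopropylcyclohexanone
Product: 3 (R)-trimethyl[(4-isopropylcyclohex-1-en-1-yl)oxy]silane, via lithium enolate 2 (not isolated)
Conditions: (S,S)-bis(1-phenylethyl)amine, n-BuLi, LiCl, THF, −78 °C; then Me3SiCl, −78 °C
Reagents that add atoms: chlorotrimethylsilane, C[Si](C)(C)Cl
Why: Enantioselective deprotonation (chiral lithium amide desymmetrisation): the C2-symmetric amide removes one of the two enantiotopic axial α-protons of the chair with equatorial isopropyl, so that O-silylation of the enolate fixes C4 as R in the enol ether.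

Step 2
Reactants: 3 (R)-trimethyl[(4-isopropylcyclohex-1-en-1-yl)oxy]silane
Product: 4 (S)-4-isopropylcyclohex-2-en-1-one
Conditions: Pd(OAc)2 (10 mol %), O2 (1 atm), DMSO, rt
Reagents that add atoms: none
Why: Saegusa–Ito oxidation: palladation of the silyl enol ether and β-hydride elimination install the C2=C3 double bond on the side of the former enol ether, O2 in DMSO turns the palladium over, and the C4 stereocentre is not touched.

Step 3
Reactants: 4 (S)-4-isopropylcyclohex-2-en-1-one; 5 acetylene
Product: 6 (1S,5S,6S)-5-isopropylbicyclo[4.2.0]oct-7-en-2-one (cis-fused; isopropyl anti to the cyclobutene)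
Conditions: hν (medium-pressure Hg lamp, Pyrex, >300 nm), C2H2-saturated acetone, −78 °C, stopped before full conversion
Reagents that add atoms: none
Why: Excitation and intersystem crossing give the triplet enone, which adds to acetylene (kept in large excess to outrun enone dimerisation) to form a triplet 1,4-biradical that collapses after spin inversion; the closest known reaction type is the enone–alkyne [2+2] photocycloaddition that gives bicyclo[4.2.0]oct-7-en-2-ones. The cyclobutene is closed by radical–radical recombination of that biradical, forming the second C–C bond across the former α- and β-carbons, and only cis fusion is attainable for a cyclobutene on a six-membered ring. The β-carbon stereocentre (C6 of 6) is set by the neighbouring isopropyl group, which shields its own face of the twisted triplet so that the first C–C bond forms anti to it; the α-carbon stereocentre (C1 of 6) then follows from the cis-fusion constraint. The step needs π-facial selectivity and survival of the β,γ-unsaturated ketone product: the adjacent stereocentre secures the first, while filtered light, low temperature and incomplete conversion limit the 1,3-acyl shift of 6.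

Step 4
Reactants: 6 (1S,5S,6S)-5-isopropylbicyclo[4.2.0]oct-7-en-2-one; 7 (chloromethyl)isopropoxydimethylsilane
Product: 10 2-(hydroxymethyl)-5-isopropylbicyclo[4.2.0]oct-7-en-2-ol (tertiary OH syn to the cyclobutene), via Grignard reagent 8 (not isolated), via hydroxysilane 9 (not isolated)
Conditions: 7, Mg, THF, rt; then 6, THF, −20 → 0 °C; H2O quench; then 30% H2O2, KF, KHCO3, THF/MeOH, rt
Reagents that add atoms: hydrogen peroxide, OO
Why: Grignard 1,2-addition followed by Tamao–Fleming oxidation: the weakly basic α-silyl Grignard reagent should attack the ketone from the convex face opposite the cyclobutene (the pseudo-axial C8a–C8 bond blocks the other face), placing C9 anti and the tertiary hydroxyl syn to the four-membered ring, and the C–Si bond is then oxidised to C–OH by basic peroxide that leaves the cyclobutene alone.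

Step 5
Reactants: 10 2-(hydroxymethyl)-5-isopropylbicyclo[4.2.0]oct-7-en-2-ol
Product: 11 bis(triethylsilyl) ether of 10 (Et3SiO on C1 and on C9)
Conditions: Et3SiOTf, 2,6-lutidine, CH2Cl2, −78 → 0 °C
Reagents that add atoms: triethylsilyl trifluoromethanesulfonate, CC[Si](CC)(CC)OS(=O)(=O)C(F)(F)F
Why: Silyl ether formation with a silyl triflate, reactive enough for the tertiary hydroxyl, masks both oxygens so that later no lactol, γ-lactone or β-lactone can form, and puts a bulky Et3SiO group next to C8a.

Step 6
Reactants: 11 bis(triethylsilyl) ether of 10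
Product: 13 cis-dialdehyde (C5 formyl on C4a; C8 formyl on C8a), via ozonide 12 (not isolated)
Conditions: O3, CH2Cl2, −78 °C; then PPh3, −78 °C → rt; used crude
Reagents that add atoms: ozone, [O-][O+]=O
Why: Ozonolysis with reductive work-up: the strained cis-disubstituted cyclobutene is the only C=C, silyl ethers tolerate ozone, and the neutral phosphine reduction of the ozonide leaves the cis-related C4a and C8a centres unepimerised.

Step 7
Reactants: 14 tert-butyl (triphenylphosphoranylidene)acetate
Product: 16 tert-butyl bromo(triphenylphosphoranylidene)acetate, via bromophosphonium bromide 15 (not isolated)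
Conditions: Br2, CH2Cl2, −78 °C; then aq. NaOH, 0 °C
Reagents that add atoms: bromine, BrBr
Why: C-Bromination of a stabilised phosphorus ylide followed by deprotonation of the resulting bromophosphonium salt is the standard route to α-halo ylides.

Step 8
Reactants: 13 cis-dialdehyde; 16 tert-butyl bromo(triphenylphosphoranylidene)acetate
Product: 17 tert-butyl (Z)-2-bromoacrylate on C5 with the C8 aldehyde intact
Conditions: 16 (1.05 equiv), CH2Cl2, 0 °C → rt
Reagents that add atoms: none
Why: Wittig olefination with a stabilised α-bromo ylide under base-free conditions: the bulky ylide should pick the equatorial C5 aldehyde next to CH(iPr) over the axial C8 aldehyde that is flanked by the fully substituted C1 with its Et3SiO group, and thermodynamic control in the oxaphosphetane puts the ester trans to C4a (Br cis, Z).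

Step 9
Reactants: 17 bromoacrylate aldehyde
Product: 18 bromoacrylate C8 carboxylic acid
Conditions: NaClO2, NaH2PO4, 2-methyl-2-butene, t-BuOH/H2O, 0 °C → rt
Reagents that add atoms: sodium chlorite, [Na+].[O-]Cl=O
Why: Pinnick oxidation at buffered pH converts the hindered aldehyde into the acid without enolising C8a and without affecting the bromoacrylate or the silyl ethers.

Step 10
Reactants: 18 bromoacrylate C8 carboxylic acid
Product: 19 hydroxy acid with an (E)-2-(hydroxymethyl)acrylate on C4a
Conditions: Bu3SnCH2OH, Pd(PPh3)4 (cat.), dioxane, 90 °C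
Reagents that add atoms: (tributylstannyl)methanol, CCCC[Sn](CCCC)(CCCC)CO
Why: Stille cross-coupling: oxidative addition of zerovalent palladium into the activated vinylic C–Br bond and transfer of CH2OH from tin replace bromine with retention of the alkene geometry, so CH2OH ends up cis to C4a.

Step 11
Reactants: 19 hydroxy acid
Product: 21 bis(triethylsilyl) seven-membered lactone tert-butyl ester, via mixed anhydride 20 (not isolated)
Conditions: 2,4,6-Cl3C6H2COCl, Et3N, THF, rt; then DMAP, toluene, high dilution, rt → 40 °C
Reagents that add atoms: none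
Why: Yamaguchi lactonisation: the C8 carboxyl is activated as the mixed anhydride and acylates the primary allylic hydroxyl, which the E-enoate and the cis relationship of the C4a and C8a substituents hold within reach for seven-membered closure, while the silylated tertiary oxygen cannot give a β-lactone.

Step 12
Reactants: 21 bis(triethylsilyl) lactone
Product: 22 lactone diol tert-butyl ester (free C1-OH and C9-OH)
Conditions: HF·pyridine, pyridine, THF, 0 °C → rt
Reagents that add atoms: none
Why: Fluoride desilylation under mildly acidic conditions removes both Et3Si groups while tert-butyl ester and lactone persist, and the freed C9 hydroxyl should not translactonise because C9 and C8 are trans-diaxial on the chair that keeps the isopropyl group equatorial.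

Step 13
Reactants: 1 4-isopropylcyclohexanone
Product: 24 (S)-trimethyl[(4-isopropylcyclohex-1-en-1-yl)oxy]silane, via lithium enolate 23 (not isolated)
Conditions: (R,R)-bis(1-phenylethyl)amine, n-BuLi, LiCl, THF, −78 °C; then Me3SiCl, −78 °C
Reagents that add atoms: chlorotrimethylsilane, C[Si](C)(C)Cl
Why: The same enantioselective deprotonation with the mirror-image lithium amide removes the other enantiotopic α-proton and gives the S-configured enol ether.

Step 14
Reactants: 24 (S)-trimethyl[(4-isopropylcyclohex-1-en-1-yl)oxy]silane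
Product: 25 (R)-4-isopropylcyclohex-2-en-1-one
Conditions: Pd(OAc)2 (10 mol %), O2 (1 atm), DMSO, rt
Reagents that add atoms: none
Why: Saegusa–Ito oxidation as in step 2 gives the R-enone without loss of configuration.

Step 15
Reactants: 25 (R)-4-isopropylcyclohex-2-en-1-one
Product: 27 trans-4-isopropyl-3-vinylcyclohex-1-en-1-yl trifluoromethanesulfonate, via magnesium enolate 26 (not isolated)
Conditions: CH2=CHMgBr, CuBr·SMe2 (10 mol %), THF, −78 °C; then 5-chloro-2-[bis(trifluoromethylsulfonyl)amino]pyridine, −78 °C → rt
Reagents that add atoms: vinylmagnesium bromide, C=C[Mg]Br; 5-chloro-2-[bis(trifluoromethylsulfonyl)amino]pyridine, FC(F)(F)S(=O)(=O)N(c1ccc(Cl)cn1)S(=O)(=O)C(F)(F)F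
Why: Copper-catalysed conjugate addition of the vinyl Grignard reagent occurs anti to the neighbouring isopropyl group (trans product), and O-triflation of the regiodefined magnesium enolate fixes the ring double bond between C4' and C5'.

Step 16
Reactants: 27 enol triflate
Product: 29 trans-6-isopropyl-3-(trifluoromethylsulfonyloxy)cyclohex-2-ene-1-carbaldehyde, via ozonide 28 (not isolated)
Conditions: O3 (1 equiv, as CH2Cl2 solution), CH2Cl2, −78 °C; then PPh3, → rt
Reagents that add atoms: ozone, [O-][O+]=O
Why: Chemoselective ozonolysis with reductive work-up: the electron-rich monosubstituted vinyl group reacts far faster than the electron-poor enol triflate when one equivalent of ozone is dosed, and the aldehyde keeps the thermodynamically preferred trans arrangement.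

Step 17
Reactants: 29 aldehyde; 16 tert-butyl bromo(triphenylphosphoranylidene)acetate
Product: 30 tert-butyl (Z)-2-bromoacrylate bearing the enol triflate ring on C3
Conditions: 16, CH2Cl2, rt
Reagents that add atoms: none
Why: Wittig olefination with the stabilised α-bromo ylide as in step 8, base-free so that the doubly activated C6' hydrogen is not removed, gives the Z-bromoacrylate (ester trans to C6').

Step 18
Reactants: 30 bromoacrylate enol triflate
Product: 31 tert-butyl (E)-2-(hydroxymethyl)-3-[trans-3-(hydroxymethyl)-6-isopropylcyclohex-2-en-1-yl]acrylate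
Conditions: Bu3SnCH2OH (2.5 equiv), Pd(PPh3)4 (cat.), LiCl, dioxane, 95 °C
Reagents that add atoms: (tributylstannyl)methanol, CCCC[Sn](CCCC)(CCCC)CO
Why: Twofold Stille cross-coupling: zerovalent palladium inserts into the enol triflate (LiCl-assisted) and into the α-bromoacrylate, and CH2OH is transferred from tin to both positions with retention of the side-chain geometry.

Step 19
Reactants: 31 diol tert-butyl ester
Product: 32 bis(tert-butyldimethylsilyl) ether of 31
Conditions: t-BuMe2SiCl, imidazole, DMF, rt
Reagents that add atoms: tert-butyldimethylsilyl chloride, CC(C)(C)[Si](C)(C)Cl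
Why: Silyl ether formation (silyl chloride/imidazole) protects both primary allylic hydroxyls for the esterification.

Step 20
Reactants: 32 bis(tert-butyldimethylsilyl) tert-butyl ester
Product: 34 bis(tert-butyldimethylsilyl)-protected acrylic acid, via trimethylsilyl ester 33 (not isolated)
Conditions: Me3SiOTf, 2,6-lutidine, CH2Cl2, 0 °C; then pH 7 buffer/MeOH
Reagents that add atoms: none
Why: Silyl triflate-mediated tert-butyl ester cleavage: O-silylation of the ester carbonyl expels isobutene to leave the trimethylsilyl ester, which is hydrolysed on work-up, while the primary silyl ethers survive the buffered conditions.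

Step 21
Reactants: 34 protected acrylic acid; 22 lactone diol tert-butyl ester
Product: 36 fully protected dimer (C9 ester; two t-BuMe2Si ethers; tert-butyl ester), via mixed anhydride 35 (not isolated)
Conditions: 34, 2,4,6-Cl3C6H2COCl, Et3N, toluene, rt; then 22, DMAP, rt
Reagents that add atoms: none
Why: Yamaguchi esterification: the mixed anhydride of the hindered enoic acid acylates, under DMAP catalysis, the primary C9 hydroxyl in preference to the tertiary C1 hydroxyl, and because the halves belong to opposite enantiomeric series any minor enantiomer ends up in a separable diastereomer.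

Step 22
Reactants: 36 fully protected dimer
Product: 38 CNP0361406.3, via persilylated intermediate 37 (not isolated)
Conditions: Me3SiOTf, 2,6-lutidine, CH2Cl2, 0 °C; then HF·pyridine, THF, 0 °C → rt; aqueous work-up
Reagents that add atoms: none
Why: The same silyl triflate-mediated tert-butyl ester cleavage (which also silylates the tertiary hydroxyl), followed in the same flask by HF·pyridine desilylation, removes every protecting group without base, which could isomerise the skipped diene or open the lactone.

Compound list
1 | 4-isopropylcyclohexanone | CC(C)C1CCC(=O)CC1 | starting material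
2 | lithium (R)-4-isopropylcyclohex-1-en-1-olate | [Li]OC1=CC[C@H](C(C)C)CC1 | intermediate (not isolated)
3 | (R)-trimethyl[(4-isopropylcyclohex-1-en-1-yl)oxy]silane | C[Si](C)(C)OC1=CC[C@H](C(C)C)CC1 | intermediate
4 | (S)-4-isopropylcyclohex-2-en-1-one | O=C1CC[C@@H](C(C)C)C=C1 | intermediate
5 | acetylene | C#C | starting material
6 | (1S,5S,6S)-5-isopropylbicyclo[4.2.0]oct-7-en-2-one, cis-fused, isopropyl anti to the cyclobutene | O=C1CC[C@@H](C(C)C)[C@@H]2C=C[C@@H]21 | intermediate
7 | (chloromethyl)isopropoxydimethylsilane | CC(C)O[Si](C)(C)CCl | starting material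
8 | [(isopropoxydimethylsilyl)methyl]magnesium chloride | CC(C)O[Si](C)(C)C[Mg]Cl | intermediate (not isolated)
9 | 2-[(isopropoxydimethylsilyl)methyl]-5-isopropylbicyclo[4.2.0]oct-7-en-2-ol, OH syn to the cyclobutene | CC(C)O[Si](C)(C)C[C@@]1(O)CC[C@@H](C(C)C)[C@@H]2C=C[C@@H]21 | intermediate (not isolated)
10 | 2-(hydroxymethyl)-5-isopropylbicyclo[4.2.0]oct-7-en-2-ol, tertiary OH syn to the cyclobutene | OC[C@@]1(O)CC[C@@H](C(C)C)[C@@H]2C=C[C@@H]21 | intermediate
11 | bis(triethylsilyl) ether of 10 | CC[Si](CC)(CC)OC[C@@]1(O[Si](CC)(CC)CC)CC[C@@H](C(C)C)[C@@H]2C=C[C@@H]21 | intermediate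
12 | ozonide (1,2,4-trioxolane) of 11, both orientations of the trioxolane | CC[Si](CC)(CC)OC[C@@]1(O[Si](CC)(CC)CC)CC[C@@H](C(C)C)[C@@H]2C3OOC(O3)[C@@H]21 | intermediate (not isolated)
13 | cis-dialdehyde: C5 formyl on C4a and C8 formyl on C8a, both syn to C1-OSiEt3, anti to isopropyl | CC[Si](CC)(CC)OC[C@@]1(O[Si](CC)(CC)CC)CC[C@@H](C(C)C)[C@H](C=O)[C@@H]1C=O | intermediate
14 | tert-butyl (triphenylphosphoranylidene)acetate | CC(C)(C)OC(=O)C=P(c1ccccc1)(c1ccccc1)c1ccccc1 | starting material
15 | (1-bromo-2-tert-butoxy-2-oxoethyl)triphenylphosphonium bromide | CC(C)(C)OC(=O)C(Br)[P+](c1ccccc1)(c1ccccc1)c1ccccc1.[Br-] | intermediate (not isolated)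
16 | tert-butyl bromo(triphenylphosphoranylidene)acetate | CC(C)(C)OC(=O)C(Br)=P(c1ccccc1)(c1ccccc1)c1ccccc1 | intermediate
17 | tert-butyl (Z)-2-bromoacrylate on C4a (from C5), C8 aldehyde on C8a | CC[Si](CC)(CC)OC[C@@]1(O[Si](CC)(CC)CC)CC[C@@H](C(C)C)[C@H](/C=C(\Br)C(=O)OC(C)(C)C)[C@@H]1C=O | intermediate
18 | bromoacrylate C8 carboxylic acid | CC[Si](CC)(CC)OC[C@@]1(O[Si](CC)(CC)CC)CC[C@@H](C(C)C)[C@H](/C=C(\Br)C(=O)OC(C)(C)C)[C@@H]1C(=O)O | intermediate
19 | hydroxy acid: (E)-2-(hydroxymethyl)acrylate on C4a, CO2H on C8a | CC[Si](CC)(CC)OC[C@@]1(O[Si](CC)(CC)CC)CC[C@@H](C(C)C)[C@H](/C=C(\CO)C(=O)OC(C)(C)C)[C@@H]1C(=O)O | intermediate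
20 | mixed 2,4,6-trichlorobenzoic anhydride of 19 | CC[Si](CC)(CC)OC[C@@]1(O[Si](CC)(CC)CC)CC[C@@H](C(C)C)[C@H](/C=C(\CO)C(=O)OC(C)(C)C)[C@@H]1C(=O)OC(=O)c2c(Cl)cc(Cl)cc2Cl | intermediate (not isolated)
21 | bis(triethylsilyl) seven-membered lactone, tert-butyl ester on C6 | CC[Si](CC)(CC)OC[C@@]1(O[Si](CC)(CC)CC)CC[C@@H](C(C)C)[C@@H]2C=C(C(=O)OC(C)(C)C)COC(=O)[C@@H]21 | intermediate
22 | lactone diol tert-butyl ester (free C1-OH and C9-OH) | OC[C@@]1(O)CC[C@@H](C(C)C)[C@@H]2C=C(C(=O)OC(C)(C)C)COC(=O)[C@@H]21 | intermediate
23 | lithium (S)-4-isopropylcyclohex-1-en-1-olate | [Li]OC1=CC[C@@H](C(C)C)CC1 | intermediate (not isolated)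
24 | (S)-trimethyl[(4-isopropylcyclohex-1-en-1-yl)oxy]silane | C[Si](C)(C)OC1=CC[C@@H](C(C)C)CC1 | intermediate
25 | (R)-4-isopropylcyclohex-2-en-1-one | O=C1CC[C@H](C(C)C)C=C1 | intermediate
26 | bromomagnesium enolate of trans-4-isopropyl-3-vinylcyclohexanone | CC(C)[C@H]1CCC(O[Mg]Br)=C[C@@H]1C=C | intermediate (not isolated)
27 | trans-4-isopropyl-3-vinylcyclohex-1-en-1-yl trifluoromethanesulfonate | CC(C)[C@H]1CCC(OS(=O)(=O)C(F)(F)F)=C[C@@H]1C=C | intermediate
28 | ozonide (1,2,4-trioxolane) of the vinyl group of 27 | CC(C)[C@H]1CCC(OS(=O)(=O)C(F)(F)F)=C[C@@H]1C2OCOO2 | intermediate (not isolated)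
29 | trans-6-isopropyl-3-(trifluoromethylsulfonyloxy)cyclohex-2-ene-1-carbaldehyde | CC(C)[C@H]1CCC(OS(=O)(=O)C(F)(F)F)=C[C@@H]1C=O | intermediate
30 | tert-butyl (Z)-2-bromo-3-[trans-6-isopropyl-3-(trifluoromethylsulfonyloxy)cyclohex-2-en-1-yl]acrylate | CC(C)[C@H]1CCC(OS(=O)(=O)C(F)(F)F)=C[C@@H]1/C=C(\Br)C(=O)OC(C)(C)C | intermediate
31 | tert-butyl (E)-2-(hydroxymethyl)-3-[trans-3-(hydroxymethyl)-6-isopropylcyclohex-2-en-1-yl]acrylate | CC(C)[C@H]1CCC(CO)=C[C@@H]1/C=C(\CO)C(=O)OC(C)(C)C | intermediate
32 | bis(tert-butyldimethylsilyl) ether of 31 | CC(C)[C@H]1CCC(CO[Si](C)(C)C(C)(C)C)=C[C@@H]1/C=C(\CO[Si](C)(C)C(C)(C)C)C(=O)OC(C)(C)C | intermediate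
33 | trimethylsilyl ester corresponding to 32 | CC(C)[C@H]1CCC(CO[Si](C)(C)C(C)(C)C)=C[C@@H]1/C=C(\CO[Si](C)(C)C(C)(C)C)C(=O)O[Si](C)(C)C | intermediate (not isolated)
34 | (E)-2-[(tert-butyldimethylsilyloxy)methyl]-3-[trans-3-[(tert-butyldimethylsilyloxy)methyl]-6-isopropylcyclohex-2-en-1-yl]acrylic acid | CC(C)[C@H]1CCC(CO[Si](C)(C)C(C)(C)C)=C[C@@H]1/C=C(\CO[Si](C)(C)C(C)(C)C)C(=O)O | intermediate
35 | mixed 2,4,6-trichlorobenzoic anhydride of 34 | CC(C)[C@H]1CCC(CO[Si](C)(C)C(C)(C)C)=C[C@@H]1/C=C(\CO[Si](C)(C)C(C)(C)C)C(=O)OC(=O)c2c(Cl)cc(Cl)cc2Cl | intermediate (not isolated)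
36 | protected dimer: C9 ester of 22 with 34 | CC(C)[C@H]1CCC(CO[Si](C)(C)C(C)(C)C)=C[C@@H]1/C=C(\CO[Si](C)(C)C(C)(C)C)C(=O)OC[C@@]1(O)CC[C@@H](C(C)C)[C@@H]2C=C(C(=O)OC(C)(C)C)COC(=O)[C@@H]21 | intermediate
37 | persilylated dimer: trimethylsilyl ester on C6, Me3SiO on C1, two t-BuMe2Si ethers | CC(C)[C@H]1CCC(CO[Si](C)(C)C(C)(C)C)=C[C@@H]1/C=C(\CO[Si](C)(C)C(C)(C)C)C(=O)OC[C@@]1(O[Si](C)(C)C)CC[C@@H](C(C)C)[C@@H]2C=C(C(=O)O[Si](C)(C)C)COC(=O)[C@@H]21 | intermediate (not isolated)
38 | CNP0361406.3 | CC(C)[C@H]1CCC(CO)=C[C@@H]1/C=C(\CO)C(=O)OC[C@@]1(O)CC[C@@H](C(C)C)[C@@H]2C=C(C(=O)O)COC(=O)[C@@H]21 | target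

Total step count: 22. Longest linear sequence: 13 steps (steps 1–6, 8–12, 21, 22); the other half takes 8 steps (13–20) and the ylide 1 step (7).

Steps most likely to fail

Step 8. The ylide may not discriminate well enough between the two formyl groups, may olefinate both, or C8a may epimerise while the C8 aldehyde waits. Fallback: tether C8 to the tertiary oxygen at the alcohol oxidation level, so that site selection no longer rests on sterics. Setting out from diol 10, selective silylation of the primary hydroxyl (t-BuPh2SiCl, imidazole) gives the C9 tert-butyldiphenylsilyl ether F1. Ozonolysis with NaBH4 work-up gives the triol F2. Acetone dimethyl acetal/PPTS ties the C1 hydroxyl and the C8 carbinol into the six-membered acetonide F3 (the alternatives would be seven-membered) and leaves only the C5 carbinol free. Parikh–Doering oxidation gives the C5 aldehyde F4, and Wittig reaction with 16 gives the bromoacrylate acetonide F5. PPTS/MeOH frees the bromoacrylate 1,3-diol F6, and TEMPO/PhI(OAc)2 followed by NaClO2 oxidises its primary carbinol to the bromoacrylate C8 acid F7. Stille hydroxymethylation as in step 10 gives the hydroxy acid F8, and Yamaguchi lactonisation (the primary allylic hydroxyl outruns the tertiary one) gives the C9-silylated lactone F9. HF·pyridine removes the silyl group and the sequence comes back to the route at 22.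

Step 3. Trapping of the triplet enone by the gaseous alkyne may be inefficient (enone dimerisation), and the β,γ-unsaturated ketone product may be consumed by secondary photolysis (1,3-acyl shift). Fallback: build the same two C–C bonds with an acetylene equivalent that gives a saturated, photostable adduct. Setting out from 4, irradiation in neat excess (E)-1,2-dichloroethene, followed by equilibration over basic Al2O3 to the cis-fused ketone, gives the dichlorocyclobutane adduct F10 (chloride epimers). Ethylene glycol/TsOH gives the dichloro ketal F11, sodium in liquid ammonia removes both chlorines to give the cyclobutene ketal F12, and dilute aqueous acid returns the sequence to the route at 6. Facial selectivity rests on the same isopropyl control as in the main step.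

Step 4. The Grignard reagent may attack from the cyclobutene face (equatorial trajectory favoured by bulky organometallics) or enolise the β,γ-unsaturated ketone. Fallback: use a small ylide that adds irreversibly and prefers the axial trajectory, and open the epoxide afterwards. Setting out from 6, Corey–Chaykovsky reaction with dimethylsulfonium methylide (Me3S+ I−, KHMDS, THF, −10 °C) gives the spiro-epoxide F13 (oxygen syn to the cyclobutene). Hydroxide opening at the CH2 terminus (KOH, DMSO/H2O, 80 °C) comes back to the route at 10.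

Further compounds
F1 | step 8 | C9 tert-butyldiphenylsilyl ether of diol 10 | CC(C)(C)[Si](OC[C@@]1(O)CC[C@@H](C(C)C)[C@@H]2C=C[C@@H]21)(c1ccccc1)c1ccccc1
F2 | step 8 | triol: C5 and C8 carbinols, free C1-OH, C9 silyl ether | CC(C)(C)[Si](OC[C@@]1(O)CC[C@@H](C(C)C)[C@H](CO)[C@@H]1CO)(c1ccccc1)c1ccccc1
F3 | step 8 | C1-O/C8-O acetonide with free C5 carbinol | CC(C)(C)[Si](OC[C@@]12CC[C@@H](C(C)C)[C@H](CO)[C@@H]1COC(C)(C)O2)(c1ccccc1)c1ccccc1
F4 | step 8 | C5 aldehyde of the acetonide | CC(C)(C)[Si](OC[C@@]12CC[C@@H](C(C)C)[C@H](C=O)[C@@H]1COC(C)(C)O2)(c1ccccc1)c1ccccc1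
F5 | step 8 | (Z)-bromoacrylate acetonide | CC(C)(C)[Si](OC[C@@]12CC[C@@H](C(C)C)[C@H](/C=C(\Br)C(=O)OC(C)(C)C)[C@@H]1COC(C)(C)O2)(c1ccccc1)c1ccccc1
F6 | step 8 | bromoacrylate 1,3-diol (C1-OH, C8 carbinol) | CC(C)(C)[Si](OC[C@@]1(O)CC[C@@H](C(C)C)[C@H](/C=C(\Br)C(=O)OC(C)(C)C)[C@@H]1CO)(c1ccccc1)c1ccccc1
F7 | step 8 | bromoacrylate C8 acid with free C1-OH | CC(C)(C)[Si](OC[C@@]1(O)CC[C@@H](C(C)C)[C@H](/C=C(\Br)C(=O)OC(C)(C)C)[C@@H]1C(=O)O)(c1ccccc1)c1ccccc1
F8 | step 8 | hydroxy acid with free C1-OH and C9 silyl ether | CC(C)(C)[Si](OC[C@@]1(O)CC[C@@H](C(C)C)[C@H](/C=C(\CO)C(=O)OC(C)(C)C)[C@@H]1C(=O)O)(c1ccccc1)c1ccccc1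
F9 | step 8 | C9 tert-butyldiphenylsilyl ether of lactone 22 | CC(C)(C)[Si](OC[C@@]1(O)CC[C@@H](C(C)C)[C@@H]2C=C(C(=O)OC(C)(C)C)COC(=O)[C@@H]21)(c1ccccc1)c1ccccc1
F10 | step 3 | cis-fused 7,8-dichloro-5-isopropylbicyclo[4.2.0]octan-2-one (chloride epimers) | O=C1CC[C@@H](C(C)C)[C@@H]2C(Cl)C(Cl)[C@@H]21
F11 | step 3 | ethylene ketal of the dichloro ketone | O1CCOC12CC[C@@H](C(C)C)[C@@H]3C(Cl)C(Cl)[C@@H]32
F12 | step 3 | ethylene ketal of 6 | O1CCOC12CC[C@@H](C(C)C)[C@@H]3C=C[C@@H]32
F13 | step 4 | spiro-epoxide of 6 (oxygen syn to the cyclobutene) | C1O[C@@]12CC[C@@H](C(C)C)[C@@H]3C=C[C@@H]32
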